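## Structural features

The target is a cembrane: a 14-membered carbocycle (C1–C14) cis-fused at C1/C2 to an α-methylene-γ-butyrolactone (C15=C17, C16=O, ring oxygen on C2). Round the large ring lie an (E)-trisubstituted alkene C3=C4 (C18), the bis-allylic methylene C5, an (E)-disubstituted alkene C6=C7, a tertiary allylic carbinol C8 (C19), two methylenes, a trisubstituted oxirane C11–C12 (C20), a secondary acetate at C13 and C14. The six stereocentres form three groups: C1/C2 (contiguous, 1S,2S, cis), C11/C12/C13 (contiguous, 11S,12R,13S, epoxide oxygen and C13 oxygen erythro) and the isolated C8 (R), which has no neighbour to be controlled from. Fragile points are the exo-methylene lactone (Michael acceptor, base-induced double-bond migration), the skipped 3,6-diene, the tertiary allylic alcohol, the acetate, and the C8 hydroxyl sitting four atoms from the epoxide carbon C11, which under acid would close a transannular tetrahydrofuran. The real difficulty is to close the 14-membered ring late, with this functionality in place, so that the remote C1/C2 and C11–C13 sectors come out in the right relative sense, and then to oxidise one of four C=C bonds. The key step exploits the fact that C13 is an oxygenated carbon bonded to C12, the methyl-bearing carbon of what is an (E)-C11=C12 alkene before epoxidation. C12–C13 is therefore an alkenyl–carbonyl bond whose formation closes the carbocycle and leaves the C13 hydroxyl as the handle that directs the epoxidation.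

## Logic of the disconnections

28 to 27: the O–acetyl bond at C13 is cut. The ester is the most base-labile group and is put on last. This frees the C13 hydroxyl as a directing group. The forward acylation must take the secondary hydroxyl and leave the tertiary C8 hydroxyl and the oxirane alone.

27 to 26: both C–O bonds of the C11/C12 oxirane are cut. The oxirane is acid-sensitive next to the C8 hydroxyl, so it is introduced only after ring closure. Two stereocentres disappear and an (E)-allylic alcohol remains. The forward step must deliver oxygen to one face of C11=C12 only (erythro to C13–OH) and to none of the other three alkenes.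

26 to 24: the ring bond C12–C13 is cut. It is the one ring bond flanked by an sp2 carbon and a carbinol, so an alkenyl metal/aldehyde union forms it together with the C13 stereocentre. The macrocycle becomes a chain carrying the intact lactone. The forward step must retain the E geometry, cyclise in preference to oligomerising, add to the Re face of the aldehyde, and tolerate the lactone and the free carbinol.

24 to 23: the C13 aldehyde is traced to its dimethyl acetal (C13–O bonds). A free aldehyde could not survive the allylation that builds the lactone. The gain is a stable, storable precursor. The hydrolysis must be mild enough for the tertiary allylic alcohol.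

23 to 16 + 21: the C1–C2 bond and the lactone C16–O bond are cut. One allylation/lactonisation then creates both lactone stereocentres and the exo-methylene group. The C1, C13–C17 unit is split off and a linear enal is left. The forward step must be syn-selective (cis-lactone), face-selective at C2 (Re), and must engage the allyl bromide but not the alkenyl iodide.

21 to 20 to 18 + 19, and 18 to 17: the C–Br bond (with allylic transposition), the C1–C15 bond and the aldehyde oxidation level are traced back. The acrylate/aldehyde union supplies the whole C1, C13–C17 piece from two bulk chemicals. The demand is that the β,β-dialkoxy aldehyde survives amine catalysis and that the bromide forms as the Z isomer.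

16 to 15 to 14: the C2 aldehyde is traced to the allylic alcohol and its silyl ether (C2–H and O–Si bonds). The C2 oxygen must be masked through the organolithium and zirconium hydride steps. The demand is a final oxidation that touches only the allylic primary alcohol.

14 to 12 to 10 to 9: the C12–I bond, the C12–C20 bond and the C11–C12 π bonds are cut back to a C11 aldehyde held as its lactol. Syn hydrometalation of a methyl alkyne is the dependable source of the (E)-2-iodoalkene. The sequence must put zirconium on C12 and not on C11, and no terminal alkene may be present, which forces the C6=C7 bond to be made first.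

9 to 8 to 7 + 4: the C6=C7 bond is cut (cross-metathesis) after adjusting C11 to the alcohol level. This joins the carbinol piece to the C2–C6 dienyl piece in one step. The forward step must be E-selective, must not move the skipped diene into conjugation, and needs the free tertiary hydroxyl; the second alkene of 5 has to be gone before ruthenium is used.

7 to 5: the C11=C bond to the isopropylidene carbon is cut. 5 delivers C6–C11, C19 and the C8 stereocentre from the chiral pool. Ozone must take the trisubstituted alkene and leave the vinyl group.

4 to 3 to 1: the O–Si bond, the C4–C18 bond and the C2–C3 bond are cut. Carbometalation of the enyne sets the (E)-C3=C4 alkene and both new carbons in one operation. It must be regioselective for the alkyne and leave the terminal alkene alone.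

## Other disconnections considered

Alternative 1: The cut is C3–C4 at the alkyne level, plus C4–C18. In the forward sense the silyl-protected seco diyne A1, with methyl-capped alkynes at C3 and C4, would be closed by the molybdenum alkylidyne Mo(≡C–C6H4–OMe)(OSiPh3)3 to cycloalkyne A2 with loss of but-2-yne. C18 would follow by trans-hydrometalation and methyl coupling, then the lactone by oxidation at C16, then epoxide and acetate.
- In its favour: alkyne metathesis is dependable for 14-membered rings and ignores the three C=C bonds. No stereocentre is formed at ring closure, so C13 can be set beforehand on an open chain under reagent control. On certainty of configuration at the ring-closing stage it is the better plan; on alkene tolerance the two are equal.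
- Against it here: the methyl group must go to C4, the alkyne carbon remote from the only nearby oxygen (on C2). A propargylic hydroxyl steers ruthenium-catalysed trans-hydrostannation to the proximal carbon, C3, so the regiochemistry is unsupported. The C4–C5–C6 enyne unit is prone to base-induced isomerisation. Four silyl ethers and the late C16 oxidation/lactonisation put roughly eight operations between A2 and the target, against two after 26.
- Comparison: mechanistically it is driven by expulsion of a volatile alkyne and is very predictable. The chosen closure is less predictable at C13 but forms a skeletal bond, a stereocentre and the directing hydroxyl at once and is far more step-economic.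

Alternative 2: The cut is C1–C14, read as a [3,3] shift. The substrate is A3, a 16-membered ring in which C13 bears an exocyclic methylene (C14) and is linked through oxygen to C17; it would arise by macrolactonisation and titanium methylenation of the C13 carbonyl. Heating A3 would form C1–C14, break O–C17 and give the 14-membered enone A4 with the C13 ketone, the C15=C17 methylene and the C1 stereocentre.
- In its favour: lactonisation is the most dependable large-ring closure. The rearrangement makes a C–C bond, the exo-methylene and the C1 centre together, so on bond-forming density it is the better plan. C13 arrives as a ketone for reagent-controlled reduction, which equals the correction path of the chosen route and is more certain than its primary substrate control.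
- Against it here: the configuration at C1 depends on chair versus boat folding of a large allyl vinyl ether and on the C1=C15 geometry, neither secured by the substrate. The 2-alkoxydiene in A3 is acid-labile and must be heated beside a skipped diene. After A4 there remain ketone reduction, desilylations, C16 oxidation, lactonisation, epoxidation and acetylation.
- Comparison: both plans leave one stereocentre to macrocyclic control (C1 there, C13 here), but an error at C13 can be repaired by oxidation and reduction, while C1 next to the lactone cannot. Step economy is clearly worse.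

Alternative 3: The cut is C11–C12. Samarium diiodide would reduce the aldehyde of the seco keto-aldehyde A5 to a ketyl that adds to the C12 methyl ketone, giving the 14-membered diol A6. Sulfonylation of the secondary C11 hydroxyl and displacement by the C12 alkoxide (inversion at C11) would then give the oxirane.
- In its favour: both oxirane carbons arrive oxygenated, so no alkene has to be singled out for epoxidation and no directing hydroxyl is needed. On chemoselectivity of the oxidation pattern it is the better plan. The aldehyde is reduced before the ketone, so the cross-coupling order is clear.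
- Against it here: two stereocentres, one quaternary, are formed in a single radical ring closure with no substrate element that secures the required pair. The silyloxy group at C13, α to the ketone, is exposed to reductive cleavage. The exo-methylene lactone cannot be present, so it and four silyl ethers must be handled after ring closure.
- Comparison: it leaves two centres to chance where the chosen plan leaves one, and it needs about eight further steps instead of two.

Key step: step 16

Remark: the epoxide oxygen and the C13 oxygen of the target are erythro (anti in the extended chain), which is what hydroxyl-directed epoxidation of the (13S)-allylic alcohol with the L-(+)-tartrate complex delivers. The C12 descriptor changes from S in 27 to R in 28 only through the ranking change on acetylation.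

Assumption: pent-1-en-4-yne and (R)-linalool of high enantiomeric purity are purchasable. The ligand antipode in step 14 is the one that sends the allyl group to the Re face of the aldehyde, to be assigned on a model enal.

## Steps

Step 1
Reactants: 1 pent-1-en-4-yne
Product: 3 (2E)-3-methylhexa-2,5-dien-1-ol, via alkenylalane 2 (not isolated)
Conditions: Me3Al (2 equiv), Cp2ZrCl2 (0.25 equiv), CH2Cl2, 0 °C to rt; then n-BuLi (1 equiv), THF, −78 °C; (CH2O)n, −78 °C to rt
Reagents that add atoms: trimethylaluminium C[Al](C)C; paraformaldehyde (as formaldehyde) C=O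
Why: Negishi zirconium-catalysed methylalumination adds CH3 and Al syn across the terminal alkyne with aluminium on the terminal carbon, which fixes C18 and the (E)-C3=C4 geometry; the alkenylalanate then adds to formaldehyde with retention to install C2. The isolated terminal alkene is not carbometalated by Cp2ZrCl2/Me3Al under these conditions.

Step 2
Reactants: 3 (2E)-3-methylhexa-2,5-dien-1-ol
Product: 4 tert-butyl(dimethyl){[(2E)-3-methylhexa-2,5-dien-1-yl]oxy}silane
Conditions: TBSCl, imidazole, CH2Cl2, 0 °C to rt
Reagents that add atoms: tert-butyldimethylsilyl chloride CC(C)(C)[Si](C)(C)Cl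
Why: Standard silylation of a primary allylic alcohol; the ether masks the C2 oxygen through the organolithium and zirconium hydride steps and is inert to ruthenium alkylidenes.

Step 3
Reactants: 5 (R)-linalool
Product: 7 (4R)-4-methylhex-5-ene-1,4-diol, via hydroxy aldehyde 6 (not isolated)
Conditions: O3 (1.0 equiv, titrated), CH2Cl2/MeOH 3:1, −78 °C; then NaBH4, −78 °C to rt
Reagents that add atoms: ozone [O-][O+]=O
Why: Ozonolysis with reductive work-up; ozone attacks the electron-rich trisubstituted alkene much faster than the vinyl group, so one equivalent cleaves only the isopropylidene end. Borohydride gives the open-chain diol, which keeps the tertiary hydroxyl free for the metathesis; C8 comes unchanged from the chiral pool.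

Step 4
Reactants: 7 (4R)-4-methylhex-5-ene-1,4-diol; 4 tert-butyl(dimethyl){[(2E)-3-methylhexa-2,5-dien-1-yl]oxy}silane
Product: 8 (4R,5E,8E)-10-[(tert-butyldimethylsilyl)oxy]-4,8-dimethyldeca-5,8-diene-1,4-diol
Conditions: 4 (2.5 equiv), second-generation Hoveyda–Grubbs catalyst (5 mol%), CH2Cl2, 40 °C
Reagents that add atoms: none
Why: Olefin cross-metathesis between a readily dimerising terminal alkene (used in excess) and a vinyl group on a quaternary carbinol, which the free hydroxyl activates and which does not homodimerise. The quaternary allylic carbon enforces the E geometry at C6=C7, and neither partner can ring-close because the second alkene of 5 was removed first.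

Step 5
Reactants: 8 (4R,5E,8E)-10-[(tert-butyldimethylsilyl)oxy]-4,8-dimethyldeca-5,8-diene-1,4-diol
Product: 9 (5R)-5-[(1E,4E)-6-[(tert-butyldimethylsilyl)oxy]-4-methylhexa-1,4-dien-1-yl]-5-methyloxolan-2-ol (anomer mixture)
Conditions: SO3·pyridine, DMSO, i-Pr2NEt, CH2Cl2, 0 °C
Reagents that add atoms: none
Why: Parikh–Doering oxidation stops at the C11 aldehyde, which the C8 hydroxyl captures as the five-membered lactol. The tertiary alcohol cannot be oxidised, and the non-acidic conditions spare the skipped diene and the silyl ether.

Step 6
Reactants: 9 (5R)-5-[(1E,4E)-6-[(tert-butyldimethylsilyl)oxy]-4-methylhexa-1,4-dien-1-yl]-5-methyloxolan-2-ol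
Product: 10 (5R,6E,9E)-11-[(tert-butyldimethylsilyl)oxy]-5,9-dimethylundeca-6,9-dien-1-yn-5-ol
Conditions: dimethyl (1-diazo-2-oxopropyl)phosphonate, K2CO3, MeOH, 0 °C to rt
Reagents that add atoms: dimethyl (1-diazo-2-oxopropyl)phosphonate CC(=O)C(=[N+]=[N-])P(=O)(OC)OC
Why: Ohira–Bestmann (Seyferth–Gilbert) homologation; methoxide unmasks the diazomethylphosphonate anion, which olefinates the aldehyde tautomer of the lactol, and loss of N2 with 1,2-hydride shift gives the terminal alkyne. This adds C12 without strong base.

Step 7
Reactants: 10 (5R,6E,9E)-11-[(tert-butyldimethylsilyl)oxy]-5,9-dimethylundeca-6,9-dien-1-yn-5-ol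
Product: 12 (6R,7E,10E)-12-[(tert-butyldimethylsilyl)oxy]-6,10-dimethyldodeca-7,10-dien-2-yn-6-ol, via dilithio alkoxide acetylide 11 (not isolated)
Conditions: n-BuLi (2.15 equiv), THF, −78 to −20 °C; MeI (1.5 equiv), −78 °C to rt
Reagents that add atoms: iodomethane CI
Why: Alkylation of a lithium acetylide; in THF the lithium tert-alkoxide is too poor a nucleophile to be O-methylated, so iodomethane reacts at carbon only and installs C20.

Step 8
Reactants: 12 (6R,7E,10E)-12-[(tert-butyldimethylsilyl)oxy]-6,10-dimethyldodeca-7,10-dien-2-yn-6-ol
Product: 14 (2E,6R,7E,10E)-12-[(tert-butyldimethylsilyl)oxy]-2-iodo-6,10-dimethyldodeca-2,7,10-trien-6-ol, via alkenylzirconocene 13 (not isolated)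
Conditions: Cp2Zr(H)Cl (3 equiv), THF, rt to 45 °C; then I2, −78 to 0 °C; aq. Na2S2O3/NaHCO3
Reagents that add atoms: iodine II
Why: Hydrozirconation–iodination; Zr–H adds syn, and with excess hydride the alkenylzirconium equilibrates to the isomer with the metal on the less hindered, methyl-bearing C12. Iodinolysis with retention gives the (E)-iodide with C10 trans to iodine. One equivalent of hydride is consumed by the hydroxyl; no terminal alkene is present and the internal alkenes react much more slowly.

Step 9
Reactants: 14 (2E,6R,7E,10E)-12-[(tert-butyldimethylsilyl)oxy]-2-iodo-6,10-dimethyldodeca-2,7,10-trien-6-ol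
Product: 15 (2E,5E,7R,10E)-11-iodo-3,7-dimethyldodeca-2,5,10-triene-1,7-diol
Conditions: Bu4NF, THF, 0 °C
Reagents that add atoms: none
Why: Fluoride cleavage of the primary silyl ether; the alkenyl iodide, the alkenes and the tertiary alcohol are unaffected.

Step 10
Reactants: 15 (2E,5E,7R,10E)-11-iodo-3,7-dimethyldodeca-2,5,10-triene-1,7-diol
Product: 16 (2E,5E,7R,10E)-7-hydroxy-11-iodo-3,7-dimethyldodeca-2,5,10-trienal
Conditions: MnO2 (activated, excess), CH2Cl2, rt
Reagents that add atoms: none
Why: MnO2 oxidises only the allylic primary alcohol; the neutral heterogeneous medium avoids conjugation of the skipped diene, and the tertiary alcohol is inert.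

Step 11
Reactants: 17 methyl 3,3-dimethoxypropanoate
Product: 18 3,3-dimethoxypropanal
Conditions: i-Bu2AlH (1.05 equiv), CH2Cl2, −78 °C; aq. potassium sodium tartrate
Reagents that add atoms: none
Why: Partial reduction of the ester; at −78 °C the tetrahedral aluminium hemiacetal persists and releases the aldehyde only on work-up. The aldehyde is used at once because it loses methanol easily.

Step 12
Reactants: 18 3,3-dimethoxypropanal; 19 methyl acrylate
Product: 20 methyl 3-hydroxy-5,5-dimethoxy-2-methylidenepentanoate (racemic)
Conditions: DABCO (0.5 equiv), 19 (3 equiv), neat, rt, 3–5 d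
Reagents that add atoms: none
Why: Morita–Baylis–Hillman reaction: amine conjugate addition to the acrylate, aldol addition to the aldehyde and loss of the amine form the C1–C15 bond. The carbinol centre need not be controlled because the next step removes it.

Step 13
Reactants: 20 methyl 3-hydroxy-5,5-dimethoxy-2-methylidenepentanoate
Product: 21 methyl (2Z)-2-(bromomethyl)-5,5-dimethoxypent-2-enoate
Conditions: NBS, Me2S, CH2Cl2, 0 °C to rt
Reagents that add atoms: N-bromosuccinimide O=C1CCC(=O)N1Br
Why: Corey–Kim type activation gives an alkoxysulfonium ion, which bromide opens at the methylene terminus with allylic transposition (SN2'). The thermodynamically favoured Z-enoate results, with the C14 chain trans to the ester; the neutral conditions keep the acetal.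

Step 14
Reactants: 16 (2E,5E,7R,10E)-7-hydroxy-11-iodo-3,7-dimethyldodeca-2,5,10-trienal; 21 methyl (2Z)-2-(bromomethyl)-5,5-dimethoxypent-2-enoate
Product: 23 (4S,5S)-4-(2,2-dimethoxyethyl)-5-[(1E,4E,6R,9E)-6-hydroxy-10-iodo-2,6-dimethylundeca-1,4,9-trien-1-yl]-3-methylideneoxolan-2-one, via silyl ether 22 (not isolated)
Conditions: CrCl2 (10 mol%, nickel-free), one enantiomer of 3,6-di-tert-butyl-1,8-bis(4-isopropyl-4,5-dihydrooxazol-2-yl)carbazole (11 mol%), i-Pr2NEt (30 mol%), Mn powder (2 equiv), TMSCl (2 equiv), THF, rt; then PPTS, MeOH, rt
Reagents that add atoms: none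
Why: Chromium-catalysed enantioselective Nozaki–Hiyama 2-(alkoxycarbonyl)allylation: divalent chromium (regenerated by Mn, released by silylation) forms the allylchromium, which adds through C1 in a chair transition state. The Z geometry places the C14 chain axial and gives the syn adduct, hence the cis-lactone, while the chiral ligand directs addition to the Re face of the enal and so sets (2S) and with it (1S). Nickel-free chromium leaves the alkenyl iodide alone, and mild acidic methanolysis removes the silyl group and closes the lactone without touching the acetal.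

Step 15
Reactants: 23 (4S,5S)-4-(2,2-dimethoxyethyl)-5-[(1E,4E,6R,9E)-6-hydroxy-10-iodo-2,6-dimethylundeca-1,4,9-trien-1-yl]-3-methylideneoxolan-2-one
Product: 24 (4S,5S)-5-[(1E,4E,6R,9E)-6-hydroxy-10-iodo-2,6-dimethylundeca-1,4,9-trien-1-yl]-3-methylidene-4-(2-oxoethyl)oxolan-2-one
Conditions: LiBF4, MeCN/H2O 50:1, rt
Reagents that add atoms: water O
Why: Lewis-acid-assisted acetal hydrolysis under nearly neutral conditions unveils the C13 aldehyde without ionising the tertiary allylic alcohol or adding water to the exo-methylene lactone.

Step 16
Reactants: 24 (4S,5S)-5-[(1E,4E,6R,9E)-6-hydroxy-10-iodo-2,6-dimethylundeca-1,4,9-trien-1-yl]-3-methylidene-4-(2-oxoethyl)oxolan-2-one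
Product: 26 (1S,2S,3E,6E,8R,11E,13S)-8,13-dihydroxycembra-3,6,11,15(17)-tetraen-16,2-olide, via alkenylchromium dichloride 25 (not isolated)
Conditions: CrCl2 (12 equiv), NiCl2 (0.1 equiv), degassed DMSO/THF 3:1, rt, 24 added by syringe pump (final 2 mM); then H2O
Reagents that add atoms: none
Why: Divalent chromium reduces NiCl2 to zerovalent nickel, which inserts into the C12–I bond with retention of the E geometry; transmetalation to trivalent chromium gives 25, which adds to the C13 aldehyde, and water releases 26. The closest known reaction type is the nickel/chromium-mediated (Nozaki–Hiyama–Kishi) macrocyclisation of alkenyl iodides onto aldehydes. The 14-membered carbocycle closes in a 14-exo-trig mode (carbonyl oxygen outside the ring), helped by high dilution and by the preorganisation from the cis-lactone and the two E-alkenes. The new centre C13 must be S, which means attack on the Re face of the aldehyde. The controlling element is the (1S) centre two atoms away together with the cis ring fusion, which fix the direction of the C14–C13 arm relative to the incoming chain, with the chromium-bound oxygen expected on the outside of the forming ring. This is substrate control through a macrocyclic transition state, so its level is a prediction and a correction path is held ready. Chemoselectivity rests on the fact that alkenylchromium reagents add to aldehydes but not to lactones or unactivated alkenes and tolerate the free tertiary hydroxyl, which only forms a chromium alkoxide.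

Step 17
Reactants: 26 (1S,2S,3E,6E,8R,11E,13S)-8,13-dihydroxycembra-3,6,11,15(17)-tetraen-16,2-olide
Product: 27 (1S,2S,3E,6E,8R,11S,12S,13S)-11,12-epoxy-8,13-dihydroxycembra-3,6,15(17)-trien-16,2-olide
Conditions: Ti(OiPr)4 (1.1 equiv), L-(+)-diisopropyl tartrate (1.3 equiv), t-BuOOH (2 equiv), 4 Å MS, CH2Cl2, −20 °C; aq. potassium sodium tartrate
Reagents that add atoms: tert-butyl hydroperoxide CC(C)(C)OO
Why: Sharpless titanium–tartrate epoxidation of a secondary allylic alcohol: the C13 alkoxide binds titanium and the peroxide oxygen is delivered to C11=C12. For the (13S)-carbinol the L-(+)-tartrate complex is the matched combination and gives the erythro epoxy alcohol, which has the target geometry, and allylic 1,2-strain from C20 works in the same sense. The tertiary C8 hydroxyl is a poor ligand for the titanium tartrate, so C6=C7 should stay, and the cold, neutral work-up avoids transannular opening of the oxirane.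

Step 18
Reactants: 27 (1S,2S,3E,6E,8R,11S,12S,13S)-11,12-epoxy-8,13-dihydroxycembra-3,6,15(17)-trien-16,2-olide
Product: 28 (1S,2S,3E,6E,8R,11S,12R,13S)-13-acetoxy-11,12-epoxy-8-hydroxycembra-3,6,15(17)-trien-16,2-olide (target)
Conditions: Ac2O, pyridine, DMAP (5 mol%), CH2Cl2, 0 °C
Reagents that add atoms: acetic anhydride CC(=O)OC(C)=O
Why: Acylation of the secondary alcohol; the tertiary C8 hydroxyl does not react at 0 °C, and the basic, non-nucleophilic medium leaves the oxirane and the lactone intact.

## Compound list

1 | pent-1-en-4-yne | C=CCC#C | starting material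
2 | dimethyl[(1E)-2-methylpenta-1,4-dien-1-yl]alane | C=CC/C(C)=C/[Al](C)C | intermediate (not isolated)
3 | (2E)-3-methylhexa-2,5-dien-1-ol | C=CC/C(C)=C/CO | intermediate
4 | tert-butyl(dimethyl){[(2E)-3-methylhexa-2,5-dien-1-yl]oxy}silane | C=CC/C(C)=C/CO[Si](C)(C)C(C)(C)C | intermediate
5 | (R)-linalool, (3R)-3,7-dimethylocta-1,6-dien-3-ol | C=C[C@](C)(O)CCC=C(C)C | starting material
6 | (4R)-4-hydroxy-4-methylhex-5-enal | C=C[C@](C)(O)CCC=O | intermediate (not isolated)
7 | (4R)-4-methylhex-5-ene-1,4-diol | C=C[C@](C)(O)CCCO | intermediate
8 | (4R,5E,8E)-10-[(tert-butyldimethylsilyl)oxy]-4,8-dimethyldeca-5,8-diene-1,4-diol | CC(C)(C)[Si](C)(C)OC/C=C(\C)C/C=C/[C@](C)(O)CCCO | intermediate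
9 | (5R)-5-[(1E,4E)-6-[(tert-butyldimethylsilyl)oxy]-4-methylhexa-1,4-dien-1-yl]-5-methyloxolan-2-ol (anomer mixture) | CC(C)(C)[Si](C)(C)OC/C=C(\C)C/C=C/[C@@]1(C)CCC(O)O1 | intermediate
10 | (5R,6E,9E)-11-[(tert-butyldimethylsilyl)oxy]-5,9-dimethylundeca-6,9-dien-1-yn-5-ol | CC(C)(C)[Si](C)(C)OC/C=C(\C)C/C=C/[C@](C)(O)CCC#C | intermediate
11 | dilithium alkoxide/acetylide of 10 | CC(C)(C)[Si](C)(C)OC/C=C(\C)C/C=C/[C@](C)(O[Li])CCC#C[Li] | intermediate (not isolated)
12 | (6R,7E,10E)-12-[(tert-butyldimethylsilyl)oxy]-6,10-dimethyldodeca-7,10-dien-2-yn-6-ol | CC(C)(C)[Si](C)(C)OC/C=C(\C)C/C=C/[C@](C)(O)CCC#CC | intermediate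
13 | (E)-alkenyl(chloro)zirconocene at C12, C8 oxygen as its chlorozirconocene alkoxide | CC(C)(C)[Si](C)(C)OC/C=C(\C)C/C=C/[C@](C)(O[Zr](Cl)(C1C=CC=C1)C1C=CC=C1)CC/C=C(\C)[Zr](Cl)(C1C=CC=C1)C1C=CC=C1 | intermediate (not isolated)
14 | (2E,6R,7E,10E)-12-[(tert-butyldimethylsilyl)oxy]-2-iodo-6,10-dimethyldodeca-2,7,10-trien-6-ol | CC(C)(C)[Si](C)(C)OC/C=C(\C)C/C=C/[C@](C)(O)CC/C=C(\C)I | intermediate
15 | (2E,5E,7R,10E)-11-iodo-3,7-dimethyldodeca-2,5,10-triene-1,7-diol | OC/C=C(\C)C/C=C/[C@](C)(O)CC/C=C(\C)I | intermediate
16 | (2E,5E,7R,10E)-7-hydroxy-11-iodo-3,7-dimethyldodeca-2,5,10-trienal | O=C/C=C(\C)C/C=C/[C@](C)(O)CC/C=C(\C)I | intermediate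
17 | methyl 3,3-dimethoxypropanoate | COC(CC(=O)OC)OC | starting material
18 | 3,3-dimethoxypropanal | COC(CC=O)OC | intermediate
19 | methyl acrylate | C=CC(=O)OC | starting material
20 | methyl 3-hydroxy-5,5-dimethoxy-2-methylidenepentanoate (racemic) | C=C(C(=O)OC)C(O)CC(OC)OC | intermediate
21 | methyl (2Z)-2-(bromomethyl)-5,5-dimethoxypent-2-enoate | COC(=O)/C(CBr)=C/CC(OC)OC | intermediate
22 | methyl (3S,4S,5E,8E,10R,13E)-3-(2,2-dimethoxyethyl)-10-hydroxy-14-iodo-6,10-dimethyl-2-methylidene-4-[(trimethylsilyl)oxy]pentadeca-5,8,13-trienoate | C=C(C(=O)OC)[C@H](CC(OC)OC)[C@@H](O[Si](C)(C)C)/C=C(\C)C/C=C/[C@](C)(O)CC/C=C(\C)I | intermediate (not isolated)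
23 | (4S,5S)-4-(2,2-dimethoxyethyl)-5-[(1E,4E,6R,9E)-6-hydroxy-10-iodo-2,6-dimethylundeca-1,4,9-trien-1-yl]-3-methylideneoxolan-2-one | C=C1C(=O)O[C@@H](/C=C(\C)C/C=C/[C@](C)(O)CC/C=C(\C)I)[C@H]1CC(OC)OC | intermediate
24 | (4S,5S)-5-[(1E,4E,6R,9E)-6-hydroxy-10-iodo-2,6-dimethylundeca-1,4,9-trien-1-yl]-3-methylidene-4-(2-oxoethyl)oxolan-2-one | C=C1C(=O)O[C@@H](/C=C(\C)C/C=C/[C@](C)(O)CC/C=C(\C)I)[C@H]1CC=O | intermediate
25 | (E)-alkenylchromium dichloride at C12 derived from 24 | C=C1C(=O)O[C@@H](/C=C(\C)C/C=C/[C@](C)(O)CC/C=C(\C)[Cr](Cl)Cl)[C@H]1CC=O | intermediate (not isolated)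
26 | (1S,2S,3E,6E,8R,11E,13S)-8,13-dihydroxycembra-3,6,11,15(17)-tetraen-16,2-olide | C=C1C(=O)O[C@H]2/C=C(\C)C/C=C/[C@](C)(O)CC/C=C(\C)[C@@H](O)C[C@@H]12 | intermediate
27 | (1S,2S,3E,6E,8R,11S,12S,13S)-11,12-epoxy-8,13-dihydroxycembra-3,6,15(17)-trien-16,2-olide | C=C1C(=O)O[C@H]2/C=C(\C)C/C=C/[C@](C)(O)CC[C@@H]3O[C@@]3(C)[C@@H](O)C[C@@H]12 | intermediate
28 | (1S,2S,3E,6E,8R,11S,12R,13S)-13-acetoxy-11,12-epoxy-8-hydroxycembra-3,6,15(17)-trien-16,2-olide | C=C1C(=O)O[C@H]2/C=C(\C)C/C=C/[C@](C)(O)CC[C@@H]3O[C@@]3(C)[C@@H](OC(C)=O)C[C@@H]12 | target

## Step count and least certain steps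

Total: 18 steps. Longest linear sequence: 14 steps (1 through steps 1, 2, 4–10 and 14–18); 13 steps from 5.

Step 16 (key step). The most likely failure is poor facial selectivity at C13, because the bias from C1 acts only through the folding of a large ring; intermolecular coupling is the second risk. The fallback sets out from 26 obtained in admixture with its C13 epimer, (13R)-8,13-dihydroxycembra-3,6,11,15(17)-tetraen-16,2-olide F1. The mixture would be oxidised with MnO2 in CH2Cl2 to the cross-conjugated 13-ketone, 8-hydroxy-13-oxocembra-3,6,11,15(17)-tetraen-16,2-olide F2. F2 would then be reduced with catecholborane and the (R)-configured methyl oxazaborolidine at −78 °C, the α-methyl alkenyl group acting as the large substituent, which returns to the route at 26.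

Step 14. The most likely failure is erosion of enantio- and diastereocontrol with a β-branched enal, through a competing ligand-free allylation, or activation of the alkenyl iodide by traces of nickel. The fallback sets out from 16 and 21 and replaces reagent control by separation. A zinc-mediated Barbier reaction (Zn dust, THF/saturated aqueous NH4Cl, rt) should give, after lactonisation on work-up, the cis-lactone 23 together with its (4R,5R)-diastereomer F3. The two differ in the relation of the lactone to C8 and would be separated by preparative HPLC, returning to the route at 23 at the cost of half the material.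

Step 17. The most likely failures are delivery of oxygen to C6=C7 through the free C8 hydroxyl, acid-promoted transannular attack of that hydroxyl on the new oxirane, or sluggish reaction because the ring cannot adopt the geometry the titanium tartrate needs. The fallback sets out from 26:
- Et3SiOTf/2,6-lutidine would give the 8,13-bis(triethylsilyl) ether F4.
- Brief PPTS/MeOH at 0 °C would remove the less hindered secondary allylic silyl group to give the 8-O-triethylsilyl 13-alcohol F5.
- VO(acac)2/t-BuOOH would give, under allylic 1,2-strain control, the erythro 8-O-triethylsilyl epoxy alcohol F6.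
- Ac2O/pyridine would give the 8-O-triethylsilyl acetate F7.
- Pyridine-buffered HF·pyridine would then release the tertiary alcohol and return to the route at 28.

Step 8. The most likely failure is incomplete regiocontrol of the Zr–H addition (metal on C11) or addition of the excess hydride to other alkenes.

Step 4. The most likely failure is migration of the skipped diene into conjugation by ruthenium hydride species, or homodimerisation of 4 outrunning cross-coupling at the hindered alkene of 7. The fallback sets out from 7 and makes the C5–C6 bond by an alkenyl–allyl coupling instead: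
- Cross-metathesis of 7 with vinylboronic acid pinacol ester would give the (E)-alkenylboronate (4R,5E)-4-methyl-6-(4,4,5,5-tetramethyl-1,3,2-dioxaborolan-2-yl)hex-5-ene-1,4-diol F8.
- Prenol would be silylated to tert-butyl(dimethyl)[(3-methylbut-2-en-1-yl)oxy]silane F9.
- SeO2/t-BuOOH would oxidise F9 to (2E)-4-[(tert-butyldimethylsilyl)oxy]-2-methylbut-2-en-1-ol F10.
- CBr4/PPh3 would convert F10 into [(2E)-4-bromo-3-methylbut-2-en-1-yl]oxy(tert-butyl)dimethylsilane F11.
- Coupling of F8 with F11 (Pd(PPh3)4, aqueous K3PO4, THF, 50 °C; zerovalent palladium attacks the unsubstituted allyl terminus) would return to the route at 8.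

Step 12. The most likely failure is β-elimination of methanol from 18 or its self-condensation during the slow amine-catalysed reaction. The fallback sets out from 18 and uses vinylalumination. Methyl propiolate with i-Bu2AlH and N-methylmorpholine N-oxide in THF at 0 °C gives the [1-(methoxycarbonyl)vinyl]aluminium reagent, which adds to 18 at low temperature. This returns to the route at 20 and makes no new isolated compound (F0).

## Further compounds

F1 | step 16 | (1S,2S,3E,6E,8R,11E,13R)-8,13-dihydroxycembra-3,6,11,15(17)-tetraen-16,2-olide | C=C1C(=O)O[C@H]2/C=C(\C)C/C=C/[C@](C)(O)CC/C=C(\C)[C@H](O)C[C@@H]12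
F2 | step 16 | (1S,2S,3E,6E,8R,11E)-8-hydroxy-13-oxocembra-3,6,11,15(17)-tetraen-16,2-olide | C=C1C(=O)O[C@H]2/C=C(\C)C/C=C/[C@](C)(O)CC/C=C(\C)C(=O)C[C@@H]12
F3 | step 14 | (4R,5R)-4-(2,2-dimethoxyethyl)-5-[(1E,4E,6R,9E)-6-hydroxy-10-iodo-2,6-dimethylundeca-1,4,9-trien-1-yl]-3-methylideneoxolan-2-one | C=C1C(=O)O[C@H](/C=C(\C)C/C=C/[C@](C)(O)CC/C=C(\C)I)[C@@H]1CC(OC)OC
F4 | step 17 | 8,13-bis(triethylsilyl) ether of 26 | C=C1C(=O)O[C@H]2/C=C(\C)C/C=C/[C@](C)(O[Si](CC)(CC)CC)CC/C=C(\C)[C@@H](O[Si](CC)(CC)CC)C[C@@H]12
F5 | step 17 | 8-O-triethylsilyl ether of 26 | C=C1C(=O)O[C@H]2/C=C(\C)C/C=C/[C@](C)(O[Si](CC)(CC)CC)CC/C=C(\C)[C@@H](O)C[C@@H]12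
F6 | step 17 | 8-O-triethylsilyl ether of 27 | C=C1C(=O)O[C@H]2/C=C(\C)C/C=C/[C@](C)(O[Si](CC)(CC)CC)CC[C@@H]3O[C@@]3(C)[C@@H](O)C[C@@H]12
F7 | step 17 | 8-O-triethylsilyl ether of 28 | C=C1C(=O)O[C@H]2/C=C(\C)C/C=C/[C@](C)(O[Si](CC)(CC)CC)CC[C@@H]3O[C@@]3(C)[C@@H](OC(C)=O)C[C@@H]12
F8 | step 4 | (4R,5E)-4-methyl-6-(4,4,5,5-tetramethyl-1,3,2-dioxaborolan-2-yl)hex-5-ene-1,4-diol | CC1(C)OB(/C=C/[C@](C)(O)CCCO)OC1(C)C
F9 | step 4 | tert-butyl(dimethyl)[(3-methylbut-2-en-1-yl)oxy]silane | CC(C)=CCO[Si](C)(C)C(C)(C)C
F10 | step 4 | (2E)-4-[(tert-butyldimethylsilyl)oxy]-2-methylbut-2-en-1-ol | OC/C(C)=C/CO[Si](C)(C)C(C)(C)C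
F11 | step 4 | [(2E)-4-bromo-3-methylbut-2-en-1-yl]oxy(tert-butyl)dimethylsilane | BrC/C(C)=C/CO[Si](C)(C)C(C)(C)C
F0 | step 12 | none | none
A1 | alternative 1 | silyl-protected seco diyne with methyl-capped alkynes at C3 and C4 | CC#CC/C=C/[C@](C)(O[Si](C)(C)C(C)(C)C)CC/C=C(\C)[C@@H](O[Si](C)(C)C(C)(C)C)C[C@@H](C(=C)CO[Si](C)(C)C(C)(C)C)[C@H](C#CC)O[Si](CC)(CC)CC
A2 | alternative 1 | 14-membered C3≡C4 cycloalkyne | C1#CC/C=C/[C@](C)(O[Si](C)(C)C(C)(C)C)CC/C=C(\C)[C@@H](O[Si](C)(C)C(C)(C)C)C[C@@H](C(=C)CO[Si](C)(C)C(C)(C)C)[C@H]1O[Si](CC)(CC)CC
A3 | alternative 2 | 16-membered enol ether (C14H2=C13–O–C17H2–C15=C1, drawn with C2 and C17 trans) | C=C1OC/C(CO[Si](C)(C)C(C)(C)C)=C/[C@@H](O[Si](C)(C)C(C)(C)C)/C=C(\C)C/C=C/[C@](C)(O[Si](CC)(CC)CC)CC/C=C1\C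
A4 | alternative 2 | 14-membered C11-en-13-one with C1 set | O=C1C[C@@H](C(=C)CO[Si](C)(C)C(C)(C)C)[C@@H](O[Si](C)(C)C(C)(C)C)/C=C(\C)C/C=C/[C@](C)(O[Si](CC)(CC)CC)CC/C=C1\C
A5 | alternative 3 | seco C11 aldehyde / C12 methyl ketone | O=CCC[C@@](C)(O[Si](CC)(CC)CC)/C=C/C/C(C)=C/[C@H](O[Si](C)(C)C(C)(C)C)[C@H](C(=C)CO[Si](C)(C)C(C)(C)C)C[C@H](O[Si](C)(C)C(C)(C)C)C(C)=O
A6 | alternative 3 | 14-membered C11,C12-diol | O[C@@H]1CC[C@@](C)(O[Si](CC)(CC)CC)/C=C/C/C(C)=C/[C@H](O[Si](C)(C)C(C)(C)C)[C@H](C(=C)CO[Si](C)(C)C(C)(C)C)C[C@H](O[Si](C)(C)C(C)(C)C)[C@]1(C)O
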